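**Retrosynthetic overview**

- The target is reached from a spiro[4.5]decenone bearing a C1 ketone, a C8 silyl ether and a C9 alcohol: C9 is acetylated, the isopropenyl group (C3) and the C1 carbinol are then set on the five-membered ring by conjugate addition and hydride reduction from the face syn to the trigonal C6, and C8 is oxidised last.
- Key disconnection C9–C10: a Prins cyclization of a C9 aldehyde onto C10 of a (Z)-configured C5=C10 alkene, the cation at C5 being intercepted by ring expansion of a 1-alkenylcyclobutanol (semipinacol 1,2-shift of the future C4 from C1 to C5).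
- Enabling feature: the spiro atom C5 lies between an oxygen-bearing carbon of the five-membered ring (C1, a latent ketone) and C10, and C9 is a carbinol carbon next to C8; C5 can therefore be a cation quenched by a cyclobutanol-to-cyclopentanone shift and C9 an aldehyde, while the C8 oxygen (silyl ether, later the ketone) is a stereocentre that relays absolute configuration and is then erased.
- Ring order: the six-membered ring closes first (C9–C10) and the five-membered ring with the spiro centre forms in the same operation by four-to-five ring expansion; the acyclic precursor comes from (R)-glyceraldehyde acetonide, 1,1-dibromopropene and cyclobutanone by Stork–Zhao olefination, Negishi coupling and alkenyllithium addition.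

Key step: step 9

Remark: locants C1–C10 are those of the spiro[4.5]decane core of the target (C1–C4 five-membered ring with the ester oxygen on C1 and isopropenyl on C3, C5 spiro atom, C6–C10 six-membered ring with the ketone at C8), and 1,1-dibromoprop-1-ene is taken to be a purchasable reagent.

**Route**

Step 1
Reactants: 1 (R)-2,2-dimethyl-1,3-dioxolane-4-carbaldehyde
Product: 2 (4S)-4-[(1Z)-2-iodoprop-1-en-1-yl]-2,2-dimethyl-1,3-dioxolane
Conditions: EtPPh3I, n-BuLi, THF, 0 °C; iodine, −78 °C; NaN(SiMe3)2, −20 °C; then 1, −78 °C → rt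
Reagents that add atoms: ethyltriphenylphosphonium iodide, CC[P+](c1ccccc1)(c1ccccc1)c1ccccc1.[I-]; iodine, [I][I]
Why: The Stork–Zhao variant of the Wittig olefination (α-iodo ylide generated in the flask) should give the trisubstituted iodoalkene with iodine cis to the dioxolane carbon under kinetic control at low temperature, and the existing stereocentre (the future C8) is untouched, its descriptor changing from R to S only because the substituent priorities change.

Step 2
Reactants: 2 (4S)-4-[(1Z)-2-iodoprop-1-en-1-yl]-2,2-dimethyl-1,3-dioxolane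
Product: 3 (2S,3Z)-4-iodopent-3-ene-1,2-diol
Conditions: AcOH/H2O (4:1), 40 °C
Reagents that add atoms: none
Why: Acid-catalysed hydrolysis of the isopropylidene acetal should free the 1,2-diol, since neither the vinyl iodide nor the allylic carbinol stereocentre reacts with warm aqueous acetic acid.

Step 3
Reactants: 3 (2S,3Z)-4-iodopent-3-ene-1,2-diol
Product: 4 (2S,3Z)-1,2-bis[(tert-butyldimethylsilyl)oxy]-4-iodopent-3-ene
Conditions: TBSCl, imidazole, DMF, rt
Reagents that add atoms: tert-butyldimethylsilyl chloride, CC(C)(C)[Si](C)(C)Cl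
Why: Silyl ether formation on both hydroxyl groups gives a protection that is inert to the organolithium steps that follow and can be differentiated later because the primary ether is far less hindered.

Step 4
Reactants: 4 (2S,3Z)-1,2-bis[(tert-butyldimethylsilyl)oxy]-4-iodopent-3-ene; 5 1,1-dibromoprop-1-ene
Product: 8 (2S,3Z,5Z)-5-bromo-1,2-bis[(tert-butyldimethylsilyl)oxy]-4-methylhepta-3,5-diene, via alkenyllithium 6 (not isolated), via alkenylzinc bromide 7 (not isolated)
Conditions: t-BuLi (2.1 equiv), Et2O, −78 °C; ZnBr2, THF, −78 → 0 °C; then 5, Pd(PPh3)4 (5 mol %), THF, 0 °C → rt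
Reagents that add atoms: none
Why: Negishi cross-coupling in which iodine–lithium exchange and transmetalation to zinc retain the Z geometry and zerovalent palladium inserts selectively into the less hindered C–Br bond of 5 that is trans to its methyl group, so that mono-coupling should leave the bromine cis to the methyl group (5Z) as the later ring closure requires.

Step 5
Reactants: 8 (2S,3Z,5Z)-5-bromo-1,2-bis[(tert-butyldimethylsilyl)oxy]-4-methylhepta-3,5-diene; 9 cyclobutanone
Product: 11 1-[(2Z,4Z,6S)-6,7-bis[(tert-butyldimethylsilyl)oxy]-4-methylhepta-2,4-dien-3-yl]cyclobutan-1-ol, via dienyllithium 10 (not isolated)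
Conditions: t-BuLi (2.1 equiv), THF/Et2O, −78 °C; then 9, −78 °C; aqueous work-up
Reagents that add atoms: none
Why: Bromine–lithium exchange with retention of alkene geometry followed by 1,2-addition of the dienyllithium to the strained and highly electrophilic ketone 9 (organolithium carbonyl addition) should give the tertiary 1-alkenylcyclobutanol with the methyl group cis to the carbinol carbon.

Step 6
Reactants: 11 1-[(2Z,4Z,6S)-6,7-bis[(tert-butyldimethylsilyl)oxy]-4-methylhepta-2,4-dien-3-yl]cyclobutan-1-ol
Product: 12 1-[(2Z,4Z,6S)-6-[(tert-butyldimethylsilyl)oxy]-7-hydroxy-4-methylhepta-2,4-dien-3-yl]cyclobutan-1-ol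
Conditions: HF·pyridine, pyridine, THF, 0 °C
Reagents that add atoms: none
Why: Selective desilylation, because buffered HF·pyridine cleaves the unhindered primary TBS ether much faster than the secondary allylic one and is mild enough to leave the acid-sensitive tertiary dienyl carbinol intact.

Step 7
Reactants: 12 1-[(2Z,4Z,6S)-6-[(tert-butyldimethylsilyl)oxy]-7-hydroxy-4-methylhepta-2,4-dien-3-yl]cyclobutan-1-ol
Product: 13 (2S,3Z,5Z)-2-[(tert-butyldimethylsilyl)oxy]-5-(1-hydroxycyclobutyl)-4-methylhepta-3,5-dienal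
Conditions: Dess–Martin periodinane, pyridine, CH2Cl2, 0 °C → rt
Reagents that add atoms: none
Why: Dess–Martin oxidation converts the primary alcohol into the aldehyde under buffered non-basic conditions that leave the tertiary alcohol untouched and should not epimerise the α-silyloxy stereocentre or isomerise the diene.

Step 8
Reactants: 13 (2S,3Z,5Z)-2-[(tert-butyldimethylsilyl)oxy]-5-(1-hydroxycyclobutyl)-4-methylhepta-3,5-dienal
Product: 14 (2S,3Z,5Z)-2-[(tert-butyldimethylsilyl)oxy]-4-methyl-5-[1-(trimethylsilyloxy)cyclobutyl]hepta-3,5-dienal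
Conditions: N-(trimethylsilyl)imidazole, CH2Cl2, rt
Reagents that add atoms: N-(trimethylsilyl)imidazole, C[Si](C)(C)n1ccnc1
Why: Silylation of the hindered tertiary alcohol with a neutral silyl donor tolerates the aldehyde and installs the silyl ether that stops the hydroxyl group from binding the Lewis acid in the key step.

Step 9
Reactants: 14 (2S,3Z,5Z)-2-[(tert-butyldimethylsilyl)oxy]-4-methyl-5-[1-(trimethylsilyloxy)cyclobutyl]hepta-3,5-dienal
Product: 16 (5S,8S,9S,10R)-8-[(tert-butyldimethylsilyl)oxy]-9-hydroxy-6,10-dimethylspiro[4.5]dec-6-en-1-one, via trimethylsilyl ether 15 (not isolated)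
Conditions: SnCl4 (1.0 equiv), CH2Cl2, −78 → −40 °C; then dilute aqueous HCl, THF, 0 °C
Reagents that add atoms: none
Why: SnCl4 activates the C9 aldehyde, C10 of the (Z)-C5=C10 alkene attacks it (Prins cyclization) and the cation developing at C5 is quenched as it forms by a 1,2-shift of one cyclobutane CH2 (the future C4) from the silyloxy carbon C1 to C5 (semipinacol), which expands the four-membered ring to the cyclopentanone, creates the spiro centre and passes the trimethylsilyl group to the C9 oxygen (15) before acidic work-up frees the alcohol. The closest known reaction type is the pinacol-terminated Prins cyclization of 1-alkenylcycloalkanol silyl ethers together with the electrophile-induced semipinacol ring expansion of 1-alkenylcyclobutanols to 2,2-disubstituted cyclopentanones. The six-membered ring closes in a 6-endo-trig mode (C5 and C10 both inside the new ring) through a half-chair that contains the (Z)-C6=C7 bond, whereas the five-membered ring is not closed by cyclization but arises from the four-membered ring by the 1,2-shift. C10 and C5 are set together by the alkene geometry and antiperiplanar addition (C9 bonds to one face of C10 and the migrating carbon arrives at the opposite face of C5, so the ketone carbon C1 ends cis to the C10 methyl), C9 is set by the tin-complexed oxygen taking the pseudo-equatorial position away from the silyloxycyclobutyl group and hence trans to the C10 methyl, and the absolute sense comes from the (S)-C8 silyl ether, which sits pseudo-equatorial and anti to the forming bond (polar Felkin–Anh arrangement) and so selects one face of C10. The step needs facial selectivity and clean migration instead of proton loss or chloride capture of the allylic cation: the first is secured by the non-chelating TBS ether and by the trimethylsilyl ether that excludes chelated or internally delivered transition states, the second by relief of cyclobutane strain and the push of the oxygen lone pair, and no regiochemical choice arises because the two ring CH2 groups of the unsubstituted cyclobutane are equivalent.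

Step 10
Reactants: 16 (5S,8S,9S,10R)-8-[(tert-butyldimethylsilyl)oxy]-9-hydroxy-6,10-dimethylspiro[4.5]dec-6-en-1-one
Product: 17 (5S,8S,9S,10R)-8-[(tert-butyldimethylsilyl)oxy]-6,10-dimethyl-1-oxospiro[4.5]dec-6-en-9-yl acetate
Conditions: Ac2O, pyridine, DMAP (catalytic), CH2Cl2, rt
Reagents that add atoms: acetic anhydride, CC(=O)OC(C)=O
Why: Acylation of the secondary alcohol under DMAP catalysis installs the C9 acetate of the target at once and protects this oxygen for the rest of the route.

Step 11
Reactants: 17 (5S,8S,9S,10R)-8-[(tert-butyldimethylsilyl)oxy]-6,10-dimethyl-1-oxospiro[4.5]dec-6-en-9-yl acetate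
Product: 18 (5S,8S,9S,10R)-8-[(tert-butyldimethylsilyl)oxy]-6,10-dimethyl-1-oxospiro[4.5]deca-2,6-dien-9-yl acetate
Conditions: IBX, 4-methoxypyridine N-oxide, DMSO, rt
Reagents that add atoms: none
Why: IBX-mediated dehydrogenation of the ketone through its enol should give the cyclopentenone with no regiochemical ambiguity because only C2 carries α-hydrogens (C5 is quaternary), while the acetate, the silyl ether and the trisubstituted alkene are inert.

Step 12
Reactants: 18 (5S,8S,9S,10R)-8-[(tert-butyldimethylsilyl)oxy]-6,10-dimethyl-1-oxospiro[4.5]deca-2,6-dien-9-yl acetate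
Product: 20 (3R,5S,8S,9S,10R)-8-[(tert-butyldimethylsilyl)oxy]-6,10-dimethyl-1-oxo-3-(prop-1-en-2-yl)spiro[4.5]dec-6-en-9-yl acetate, via silyl enol ether 19 (not isolated)
Conditions: CH2=C(CH3)MgBr, CuBr·SMe2 (10 mol %), TMSCl, THF, −78 °C; then cold dilute aqueous HCl
Reagents that add atoms: isopropenylmagnesium bromide, C=C(C)[Mg]Br
Why: Copper-catalysed conjugate addition of the Grignard reagent with chlorosilane trapping should deliver the isopropenyl group to C3 from the face of the five-membered ring that is syn to the trigonal C6, because the equatorial C10 methyl group is gauche to both C1 and C4 and shields the other face, which sets C3 with isopropenyl cis to C6, and cold dilute acid then hydrolyses the silyl enol ether.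

Step 13
Reactants: 20 (3R,5S,8S,9S,10R)-8-[(tert-butyldimethylsilyl)oxy]-6,10-dimethyl-1-oxo-3-(prop-1-en-2-yl)spiro[4.5]dec-6-en-9-yl acetate
Product: 21 (1S,3R,5S,8S,9S,10R)-8-[(tert-butyldimethylsilyl)oxy]-1-hydroxy-6,10-dimethyl-3-(prop-1-en-2-yl)spiro[4.5]dec-6-en-9-yl acetate
Conditions: NaBH4, MeOH/THF, −40 °C
Reagents that add atoms: none
Why: Hydride reduction of the ketone should again occur from the face syn to C6, the opposite face being blocked by the C10 methyl group and the axial hydrogen at C9, which places the new C1 hydroxyl cis to C10 (1S) without touching the acetate at low temperature.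

Step 14
Reactants: 21 (1S,3R,5S,8S,9S,10R)-8-[(tert-butyldimethylsilyl)oxy]-1-hydroxy-6,10-dimethyl-3-(prop-1-en-2-yl)spiro[4.5]dec-6-en-9-yl acetate
Product: 22 (1S,3R,5S,8S,9S,10R)-9-acetoxy-8-[(tert-butyldimethylsilyl)oxy]-6,10-dimethyl-3-(prop-1-en-2-yl)spiro[4.5]dec-6-en-1-yl 3-methylbut-2-enoate
Conditions: 3-methylbut-2-enoyl chloride, pyridine, DMAP (catalytic), CH2Cl2, 0 °C → rt
Reagents that add atoms: 3-methylbut-2-enoyl chloride, CC(C)=CC(=O)Cl
Why: Esterification of the hindered secondary alcohol with the acid chloride under DMAP catalysis installs the 3-methylbut-2-enoate, and pyridine is chosen as base because stronger trialkylamines would deconjugate the acyl group through a vinylketene.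

Step 15
Reactants: 22 (1S,3R,5S,8S,9S,10R)-9-acetoxy-8-[(tert-butyldimethylsilyl)oxy]-6,10-dimethyl-3-(prop-1-en-2-yl)spiro[4.5]dec-6-en-1-yl 3-methylbut-2-enoate
Product: 23 (1S,3R,5S,8S,9S,10R)-9-acetoxy-8-hydroxy-6,10-dimethyl-3-(prop-1-en-2-yl)spiro[4.5]dec-6-en-1-yl 3-methylbut-2-enoate
Conditions: HF·pyridine, THF, 0 °C → rt
Reagents that add atoms: none
Why: Acidic fluoride desilylation removes the secondary TBS ether without the base-induced acetyl migration from the C9 oxygen to the neighbouring C8 oxygen that a basic fluoride source could cause.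

Step 16
Reactants: 23 (1S,3R,5S,8S,9S,10R)-9-acetoxy-8-hydroxy-6,10-dimethyl-3-(prop-1-en-2-yl)spiro[4.5]dec-6-en-1-yl 3-methylbut-2-enoate
Product: 24 (1S,3R,5S,9S,10R)-9-acetoxy-6,10-dimethyl-8-oxo-3-(prop-1-en-2-yl)spiro[4.5]dec-6-en-1-yl 3-methylbut-2-enoate
Conditions: Dess–Martin periodinane, pyridine, CH2Cl2, rt
Reagents that add atoms: none
Why: Dess–Martin oxidation of the allylic alcohol gives the enone and thereby erases the relay stereocentre at C8, and the now enolisable C9 centre is already in its stable arrangement with acetate and C10 methyl trans and both equatorial, so the non-basic conditions should deliver 24 without epimerisation.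

**Compound list**

1 | (R)-2,2-dimethyl-1,3-dioxolane-4-carbaldehyde ((R)-glyceraldehyde acetonide) | O=C[C@H]1COC(C)(C)O1 | starting material
2 | (4S)-4-[(1Z)-2-iodoprop-1-en-1-yl]-2,2-dimethyl-1,3-dioxolane | I/C(C)=C\[C@H]1COC(C)(C)O1 | intermediate
3 | (2S,3Z)-4-iodopent-3-ene-1,2-diol | I/C(C)=C\[C@H](O)CO | intermediate
4 | (2S,3Z)-1,2-bis[(tert-butyldimethylsilyl)oxy]-4-iodopent-3-ene | I/C(C)=C\[C@H](O[Si](C)(C)C(C)(C)C)CO[Si](C)(C)C(C)(C)C | intermediate
5 | 1,1-dibromoprop-1-ene | CC=C(Br)Br | starting material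
6 | alkenyllithium from 4, [(2E,4S)-4,5-bis[(tert-butyldimethylsilyl)oxy]pent-2-en-2-yl]lithium (lithium in place of iodine, geometry retained) | [Li]/C(C)=C\[C@H](O[Si](C)(C)C(C)(C)C)CO[Si](C)(C)C(C)(C)C | intermediate
7 | alkenylzinc bromide from 6, [(2Z,4S)-4,5-bis[(tert-butyldimethylsilyl)oxy]pent-2-en-2-yl]zinc bromide | Br[Zn]/C(C)=C\[C@H](O[Si](C)(C)C(C)(C)C)CO[Si](C)(C)C(C)(C)C | intermediate
8 | (2S,3Z,5Z)-5-bromo-1,2-bis[(tert-butyldimethylsilyl)oxy]-4-methylhepta-3,5-diene | CC(C)(C)[Si](C)(C)OC[C@@H](O[Si](C)(C)C(C)(C)C)/C=C(C)\C(Br)=C\C | intermediate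
9 | cyclobutanone | O=C1CCC1 | starting material
10 | dienyllithium from 8, [(2E,4Z,6S)-6,7-bis[(tert-butyldimethylsilyl)oxy]-4-methylhepta-2,4-dien-3-yl]lithium (lithium in place of bromine, geometry retained) | CC(C)(C)[Si](C)(C)OC[C@@H](O[Si](C)(C)C(C)(C)C)/C=C(C)\C([Li])=C\C | intermediate
11 | 1-[(2Z,4Z,6S)-6,7-bis[(tert-butyldimethylsilyl)oxy]-4-methylhepta-2,4-dien-3-yl]cyclobutan-1-ol | CC(C)(C)[Si](C)(C)OC[C@@H](O[Si](C)(C)C(C)(C)C)/C=C(C)\C(=C\C)C1(O)CCC1 | intermediate
12 | 1-[(2Z,4Z,6S)-6-[(tert-butyldimethylsilyl)oxy]-7-hydroxy-4-methylhepta-2,4-dien-3-yl]cyclobutan-1-ol | OC[C@@H](O[Si](C)(C)C(C)(C)C)/C=C(C)\C(=C\C)C1(O)CCC1 | intermediate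
13 | (2S,3Z,5Z)-2-[(tert-butyldimethylsilyl)oxy]-5-(1-hydroxycyclobutyl)-4-methylhepta-3,5-dienal | O=C[C@@H](O[Si](C)(C)C(C)(C)C)/C=C(C)\C(=C\C)C1(O)CCC1 | intermediate
14 | (2S,3Z,5Z)-2-[(tert-butyldimethylsilyl)oxy]-4-methyl-5-[1-(trimethylsilyloxy)cyclobutyl]hepta-3,5-dienal | O=C[C@@H](O[Si](C)(C)C(C)(C)C)/C=C(C)\C(=C\C)C1(O[Si](C)(C)C)CCC1 | intermediate
15 | (5S,8S,9S,10R)-8-[(tert-butyldimethylsilyl)oxy]-6,10-dimethyl-9-(trimethylsilyloxy)spiro[4.5]dec-6-en-1-one | C1CC(=O)[C@]2(C1)C(C)=C[C@H](O[Si](C)(C)C(C)(C)C)[C@@H](O[Si](C)(C)C)[C@@H]2C | intermediate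
16 | (5S,8S,9S,10R)-8-[(tert-butyldimethylsilyl)oxy]-9-hydroxy-6,10-dimethylspiro[4.5]dec-6-en-1-one | C1CC(=O)[C@]2(C1)C(C)=C[C@H](O[Si](C)(C)C(C)(C)C)[C@@H](O)[C@@H]2C | intermediate
17 | (5S,8S,9S,10R)-8-[(tert-butyldimethylsilyl)oxy]-6,10-dimethyl-1-oxospiro[4.5]dec-6-en-9-yl acetate | C1CC(=O)[C@]2(C1)C(C)=C[C@H](O[Si](C)(C)C(C)(C)C)[C@@H](OC(C)=O)[C@@H]2C | intermediate
18 | (5S,8S,9S,10R)-8-[(tert-butyldimethylsilyl)oxy]-6,10-dimethyl-1-oxospiro[4.5]deca-2,6-dien-9-yl acetate | C1=CC(=O)[C@]2(C1)C(C)=C[C@H](O[Si](C)(C)C(C)(C)C)[C@@H](OC(C)=O)[C@@H]2C | intermediate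
19 | (3R,5S,8S,9S,10R)-8-[(tert-butyldimethylsilyl)oxy]-6,10-dimethyl-3-(prop-1-en-2-yl)-1-(trimethylsilyloxy)spiro[4.5]deca-1,6-dien-9-yl acetate | C=C(C)[C@H]1C=C(O[Si](C)(C)C)[C@]2(C1)C(C)=C[C@H](O[Si](C)(C)C(C)(C)C)[C@@H](OC(C)=O)[C@@H]2C | intermediate
20 | (3R,5S,8S,9S,10R)-8-[(tert-butyldimethylsilyl)oxy]-6,10-dimethyl-1-oxo-3-(prop-1-en-2-yl)spiro[4.5]dec-6-en-9-yl acetate | C=C(C)[C@H]1CC(=O)[C@]2(C1)C(C)=C[C@H](O[Si](C)(C)C(C)(C)C)[C@@H](OC(C)=O)[C@@H]2C | intermediate
21 | (1S,3R,5S,8S,9S,10R)-8-[(tert-butyldimethylsilyl)oxy]-1-hydroxy-6,10-dimethyl-3-(prop-1-en-2-yl)spiro[4.5]dec-6-en-9-yl acetate | C=C(C)[C@H]1C[C@H](O)[C@]2(C1)C(C)=C[C@H](O[Si](C)(C)C(C)(C)C)[C@@H](OC(C)=O)[C@@H]2C | intermediate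
22 | (1S,3R,5S,8S,9S,10R)-9-acetoxy-8-[(tert-butyldimethylsilyl)oxy]-6,10-dimethyl-3-(prop-1-en-2-yl)spiro[4.5]dec-6-en-1-yl 3-methylbut-2-enoate | C=C(C)[C@H]1C[C@H](OC(=O)C=C(C)C)[C@]2(C1)C(C)=C[C@H](O[Si](C)(C)C(C)(C)C)[C@@H](OC(C)=O)[C@@H]2C | intermediate
23 | (1S,3R,5S,8S,9S,10R)-9-acetoxy-8-hydroxy-6,10-dimethyl-3-(prop-1-en-2-yl)spiro[4.5]dec-6-en-1-yl 3-methylbut-2-enoate | C=C(C)[C@H]1C[C@H](OC(=O)C=C(C)C)[C@]2(C1)C(C)=C[C@H](O)[C@@H](OC(C)=O)[C@@H]2C | intermediate
24 | (1S,3R,5S,9S,10R)-9-acetoxy-6,10-dimethyl-8-oxo-3-(prop-1-en-2-yl)spiro[4.5]dec-6-en-1-yl 3-methylbut-2-enoate | C=C(C)[C@H]1C[C@H](OC(=O)C=C(C)C)[C@]2(C1)C(C)=CC(=O)[C@@H](OC(C)=O)[C@@H]2C | target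

**Step count and risks**

Total step count: 16. Longest linear sequence: 16 steps (from 1 to 24; 5 and 9 enter as purchased fragments).

Steps most likely to fail:

Step 9. The ring closure may proceed with insufficient facial discrimination by the C8 stereocentre, or the allylic cation may lose a proton or be captured by chloride before the ring carbon migrates. The fallback sets out from 11 and comes back at 16, and makes the quaternary centre first under reagent control. A halogen-induced semipinacol ring expansion of 11 (N-bromosuccinimide with a cinchona-alkaloid-derived catalyst such as (DHQD)2PHAL) should give the bromo ketone F1. Buffered HF·pyridine then frees the primary alcohol in the bromo hydroxy ketone F2, and Dess–Martin oxidation gives the bromo aldehyde F3. The C9–C10 bond is finally closed by an intramolecular Barbier reaction with SmI2 (THF, HMPA, −78 °C), whose chair-like transition state should place methyl and hydroxyl equatorial, to reach 16.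

Step 12. The organocopper reagent may approach from the face syn to C10 if the vinylic methyl group on C6 proves the larger obstacle, which would give the C3 epimer. The fallback sets out from 18 and comes back at 20. The same copper-catalysed addition with chlorotrimethylsilane trapping is run, and the resulting silyl enol ether, then mainly the C3-epimeric silyl enol ether F4, is oxidised by the Saegusa–Ito reaction (Pd(OAc)2, MeCN) to the cross-conjugated dienone F5, in which C3 is trigonal. Conjugate reduction with [(Ph3P)CuH]6 then delivers hydrogen instead of carbon from that same preferred face, which leaves the isopropenyl group syn to C6 as in 20.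

Step 13. Hydride may be delivered to the other face of the C1 carbonyl (syn to C10) if the isopropenyl group at C3, which lies on the C6 face, outweighs the shielding by the C10 methyl group, which would give the C1 epimer. The fallback sets out from 20 and comes back at 22. The epimeric alcohol F6 is esterified with inversion by a Mitsunobu reaction with 3-methylbut-2-enoic acid (PPh3, DIAD, toluene), which installs the ester and corrects C1 in one operation.

Further compounds
F1 | step 9 | (2S)-2-[(1R)-1-bromoethyl]-2-[(2Z,4S)-4,5-bis[(tert-butyldimethylsilyl)oxy]pent-2-en-2-yl]cyclopentan-1-one | C1CC(=O)[C@@](C1)([C@H](Br)C)/C(C)=C\[C@H](O[Si](C)(C)C(C)(C)C)CO[Si](C)(C)C(C)(C)C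
F2 | step 9 | (2S)-2-[(1R)-1-bromoethyl]-2-[(2Z,4S)-4-[(tert-butyldimethylsilyl)oxy]-5-hydroxypent-2-en-2-yl]cyclopentan-1-one | C1CC(=O)[C@@](C1)([C@H](Br)C)/C(C)=C\[C@H](O[Si](C)(C)C(C)(C)C)CO
F3 | step 9 | (2S,3Z)-4-[(1S)-1-[(1R)-1-bromoethyl]-2-oxocyclopentyl]-2-[(tert-butyldimethylsilyl)oxy]pent-3-enal | C1CC(=O)[C@@](C1)([C@H](Br)C)/C(C)=C\[C@H](O[Si](C)(C)C(C)(C)C)C=O
F4 | step 12 | (3S,5S,8S,9S,10R)-8-[(tert-butyldimethylsilyl)oxy]-6,10-dimethyl-3-(prop-1-en-2-yl)-1-(trimethylsilyloxy)spiro[4.5]deca-1,6-dien-9-yl acetate | C=C(C)[C@@H]1C=C(O[Si](C)(C)C)[C@]2(C1)C(C)=C[C@H](O[Si](C)(C)C(C)(C)C)[C@@H](OC(C)=O)[C@@H]2C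
F5 | step 12 | (5S,8S,9S,10R)-8-[(tert-butyldimethylsilyl)oxy]-6,10-dimethyl-1-oxo-3-(prop-1-en-2-yl)spiro[4.5]deca-2,6-dien-9-yl acetate | C=C(C)C1=CC(=O)[C@]2(C1)C(C)=C[C@H](O[Si](C)(C)C(C)(C)C)[C@@H](OC(C)=O)[C@@H]2C
F6 | step 13 | (1R,3R,5S,8S,9S,10R)-8-[(tert-butyldimethylsilyl)oxy]-1-hydroxy-6,10-dimethyl-3-(prop-1-en-2-yl)spiro[4.5]dec-6-en-9-yl acetate | C=C(C)[C@H]1C[C@@H](O)[C@]2(C1)C(C)=C[C@H](O[Si](C)(C)C(C)(C)C)[C@@H](OC(C)=O)[C@@H]2C
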